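**Retrosynthetic overview**

1. Target ⇐ removal of seven MOM groups ⇐ base epimerisation at the ketone α-carbon (ring C6) of the endo [4+2] adduct. An E-enone dienophile gives aroyl and 4-oxyphenyl trans, whereas the target has them cis, with the aroyl trans to the resorcinol aryl on C1.
2. Endo adduct ⇐ late enantioselective Diels–Alder union of two chalcones of equal size; the cyclohexene is the only ring formed in the route.
3. Dienophile chalcone and diene chalcone ⇐ Claisen–Schmidt condensations of one prenylated aryl methyl ketone with two protected hydroxybenzaldehydes; the diene ⇐ prenyl group by Schenck ene/reduction, then dehydration.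
4. Aryl ketone ⇐ resorcinol by two directed ortho-lithiations (prenyl bromide, then N-methoxy-N-methylacetamide); aldehydes ⇐ 4-bromophenol and resorcinol by formylation.

Assumption: the (R)-VANOL boron promoter is taken to give the (1S,5S,6R) endo adduct (the natural kuwanon-type sense); if the sense proves opposite, (S)-VANOL is used with no other change.

**Route**

Step 1
Reactants: 1 resorcinol
Product: 2 1,3-bis(methoxymethoxy)benzene
Conditions: MOMCl, i-Pr2NEt, CH2Cl2, 0 °C → rt
Reagents that add atoms: chloromethyl methyl ether (MOMCl), COCCl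
Why: O-alkylation of both phenols gives the bis-acetal, whose two OMOM groups direct the lithiations that follow.

Step 2
Reactants: 2 1,3-bis(methoxymethoxy)benzene; 3 prenyl bromide (1-bromo-3-methylbut-2-ene)
Product: 5 1,3-bis(methoxymethoxy)-2-(3-methylbut-2-en-1-yl)benzene, via C2 aryllithium 4 (not isolated)
Conditions: n-BuLi, THF, 0 °C → rt; then 3, −78 °C → rt
Reagents that add atoms: none
Why: Directed ortho-metalation at the position flanked by both OMOM groups, then SN2 alkylation of the aryllithium, installs the prenyl group regiospecifically.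

Step 3
Reactants: 5 1,3-bis(methoxymethoxy)-2-(3-methylbut-2-en-1-yl)benzene; 6 N-methoxy-N-methylacetamide
Product: 9 1-[2,4-bis(methoxymethoxy)-3-(3-methylbut-2-en-1-yl)phenyl]ethan-1-one, via C4 aryllithium 7 (not isolated), via tetrahedral lithium adduct 8 (not isolated)
Conditions: n-BuLi, TMEDA, THF, 0 °C; then 6, −78 → 0 °C; H2O
Reagents that add atoms: none
Why: A second OMOM-directed ortho-metalation (kinetic ring lithiation) and Weinreb amide acylation give the methyl ketone, the chelated tetrahedral adduct preventing over-addition.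

Step 4
Reactants: 9 1-[2,4-bis(methoxymethoxy)-3-(3-methylbut-2-en-1-yl)phenyl]ethan-1-one
Product: 10 1-[2-hydroxy-4-(methoxymethoxy)-3-(3-methylbut-2-en-1-yl)phenyl]ethan-1-one
Conditions: HCl (0.1 M in MeOH), 0 °C → rt, stopped at mono-cleavage
Reagents that add atoms: none
Why: Acid-catalysed acetal methanolysis is selective for the MOM group ortho to the acetyl, because it is the compressed one (between acetyl and prenyl) and its loss releases a phenol hydrogen-bonded to the carbonyl.

Step 5
Reactants: 11 4-bromophenol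
Product: 12 1-bromo-4-(methoxymethoxy)benzene
Conditions: MOMCl, i-Pr2NEt, CH2Cl2, 0 °C → rt
Reagents that add atoms: chloromethyl methyl ether (MOMCl), COCCl
Why: O-alkylation masks the phenol as a base-stable acetal before halogen–metal exchange.

Step 6
Reactants: 12 1-bromo-4-(methoxymethoxy)benzene
Product: 15 4-(methoxymethoxy)benzaldehyde, via aryllithium 13 (not isolated), via lithium hemiaminal alkoxide 14 (not isolated)
Conditions: n-BuLi, THF, −78 °C; then DMF, −78 °C → rt; H2O
Reagents that add atoms: N,N-dimethylformamide (DMF), CN(C)C=O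
Why: Bromine–lithium exchange followed by Bouveault formylation with DMF gives the para-aldehyde with no regiochemical ambiguity.

Step 7
Reactants: 10 1-[2-hydroxy-4-(methoxymethoxy)-3-(3-methylbut-2-en-1-yl)phenyl]ethan-1-one; 15 4-(methoxymethoxy)benzaldehyde
Product: 16 (E)-1-[2-hydroxy-4-(methoxymethoxy)-3-(3-methylbut-2-en-1-yl)phenyl]-3-[4-(methoxymethoxy)phenyl]prop-2-en-1-one
Conditions: KOH, EtOH/H2O, rt, 36 h; then dilute HCl to pH 6
Reagents that add atoms: none
Why: Claisen–Schmidt condensation (crossed aldol, E1cB dehydration) gives the E-chalcone and keeps the chelated 2'-OH needed for boron activation in the cycloaddition.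

Step 8
Reactants: 9 1-[2,4-bis(methoxymethoxy)-3-(3-methylbut-2-en-1-yl)phenyl]ethan-1-one
Product: 18 1-[3-[(E)-3-hydroxy-3-methylbut-1-en-1-yl]-2,4-bis(methoxymethoxy)phenyl]ethan-1-one, via allylic hydroperoxide 17 (not isolated)
Conditions: O2, tetraphenylporphyrin (cat.), visible light, CH2Cl2, 0 °C; then PPh3, rt
Reagents that add atoms: dioxygen, O=O
Why: Schenck ene reaction of singlet oxygen with the prenyl alkene (benzylic H abstraction, shift of the double bond to the E-styrene) and in-flask phosphine reduction give the tertiary allylic alcohol.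

Step 9
Reactants: 1 resorcinol
Product: 20 2,4-dihydroxybenzaldehyde, via aryl iminium chloride 19 (not isolated)
Conditions: POCl3, DMF, MeCN, −15 °C → rt; then H2O, 50 °C
Reagents that add atoms: N,N-dimethylformamide (DMF), CN(C)C=O; water, O
Why: Vilsmeier–Haack formylation attacks the position ortho to one hydroxyl and para to the other, and hydrolysis of the iminium salt gives the aldehyde.

Step 10
Reactants: 20 2,4-dihydroxybenzaldehyde
Product: 21 2,4-bis(methoxymethoxy)benzaldehyde
Conditions: MOMCl (3 equiv), i-Pr2NEt, CH2Cl2, 0 → 40 °C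
Reagents that add atoms: chloromethyl methyl ether (MOMCl), COCCl
Why: O-alkylation of both phenols (the chelated one needs excess reagent and warming) removes all acidic protons before the aldol step.

Step 11
Reactants: 18 1-[3-[(E)-3-hydroxy-3-methylbut-1-en-1-yl]-2,4-bis(methoxymethoxy)phenyl]ethan-1-one; 21 2,4-bis(methoxymethoxy)benzaldehyde
Product: 22 (E)-3-[2,4-bis(methoxymethoxy)phenyl]-1-[3-[(E)-3-hydroxy-3-methylbut-1-en-1-yl]-2,4-bis(methoxymethoxy)phenyl]prop-2-en-1-one
Conditions: KOH, EtOH, rt, 24 h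
Reagents that add atoms: none
Why: Claisen–Schmidt condensation gives the E-chalcone; the tertiary allylic alcohol and the MOM ethers are inert to hydroxide.

Step 12
Reactants: 22 (E)-3-[2,4-bis(methoxymethoxy)phenyl]-1-[3-[(E)-3-hydroxy-3-methylbut-1-en-1-yl]-2,4-bis(methoxymethoxy)phenyl]prop-2-en-1-one
Product: 23 (E)-3-[2,4-bis(methoxymethoxy)phenyl]-1-[2,4-bis(methoxymethoxy)-3-[(E)-3-methylbuta-1,3-dien-1-yl]phenyl]prop-2-en-1-one
Conditions: Burgess reagent, THF, 50 °C; used at once
Reagents that add atoms: none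
Why: Burgess dehydration (syn elimination of the sulfamate ester) can only take a methyl hydrogen, so the 2-substituted terminal diene forms under neutral conditions with the E-styrene bond untouched.

Step 13
Reactants: 16 (E)-1-[2-hydroxy-4-(methoxymethoxy)-3-(3-methylbut-2-en-1-yl)phenyl]-3-[4-(methoxymethoxy)phenyl]prop-2-en-1-one; 23 (E)-3-[2,4-bis(methoxymethoxy)phenyl]-1-[2,4-bis(methoxymethoxy)-3-[(E)-3-methylbuta-1,3-dien-1-yl]phenyl]prop-2-en-1-one
Product: 26 (E)-1-[3-[(1S,5S,6R)-6-[2-hydroxy-4-(methoxymethoxy)-3-(3-methylbut-2-en-1-yl)benzoyl]-5-[4-(methoxymethoxy)phenyl]-3-methylcyclohex-2-en-1-yl]-2,4-bis(methoxymethoxy)phenyl]-3-[2,4-bis(methoxymethoxy)phenyl]prop-2-en-1-one (endo adduct: aroyl cis to the C1 aryl and trans to the C5 aryl), via dienophile VANOL borate 24 (not isolated), via adduct VANOL borate 25 (not isolated)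
Conditions: (R)-VANOL, BH3·THF, AcOH, THF, rt, then evaporate (1.2 equiv promoter); 16, 23 (1.5 equiv), PhCF3, rt, 48 h; H2O work-up; chromatography
Reagents that add atoms: none
Why: Chiral-borate-promoted asymmetric Diels–Alder reaction: only the 2'-hydroxychalcone 16 chelates boron and is activated; the diene CH2 terminus bonds to the enone β-carbon. The chiral borate shields one enone face and fixes C1 and C5; the E-enone gives the 5,6-trans relation and the endo mode the 1,6-cis relation. About as much exo isomer is expected and is removed by chromatography.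

Step 14
Reactants: 26 the (1S,5S,6R) endo adduct with the free 2-hydroxyl on the benzoyl ring
Product: 27 (E)-1-[3-[(1S,5S,6R)-6-[2,4-bis(methoxymethoxy)-3-(3-methylbut-2-en-1-yl)benzoyl]-5-[4-(methoxymethoxy)phenyl]-3-methylcyclohex-2-en-1-yl]-2,4-bis(methoxymethoxy)phenyl]-3-[2,4-bis(methoxymethoxy)phenyl]prop-2-en-1-one
Conditions: MOMCl, i-Pr2NEt, CH2Cl2, 40 °C
Reagents that add atoms: chloromethyl methyl ether (MOMCl), COCCl
Why: O-alkylation of the last phenol removes the acidic proton, so the base in the next step acts only at the ketone α-carbon.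

Step 15
Reactants: 27 the hepta-MOM (1S,5S,6R) endo adduct
Product: 28 (E)-1-[3-[(1S,5S,6S)-6-[2,4-bis(methoxymethoxy)-3-(3-methylbut-2-en-1-yl)benzoyl]-5-[4-(methoxymethoxy)phenyl]-3-methylcyclohex-2-en-1-yl]-2,4-bis(methoxymethoxy)phenyl]-3-[2,4-bis(methoxymethoxy)phenyl]prop-2-en-1-one (aroyl trans to the C1 aryl and cis to the C5 aryl)
Conditions: DBU (0.3 equiv), toluene, 60 °C, to equilibrium; chromatography, recovered 27 recycled
Reagents that add atoms: none
Why: Base-mediated epimerisation through the ketone enolate inverts only C6 (C1 and C5 carry no acidic hydrogen). The inversion moves the aroyl group trans to the bulky di-ortho-substituted aryl at the price of a cis relation to the smaller 4-aryl, so 28 is expected to be at least a major equilibrium component; the equilibrium position is not known in advance.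

Step 16
Reactants: 28 the hepta-MOM (1S,5S,6S) ketone
Product: 29 (E)-1-[3-[(1S,5S,6S)-6-[2,4-dihydroxy-3-(3-methylbut-2-en-1-yl)benzoyl]-5-(4-hydroxyphenyl)-3-methylcyclohex-2-en-1-yl]-2,4-dihydroxyphenyl]-3-(2,4-dihydroxyphenyl)prop-2-en-1-one
Conditions: HCl (1.25 M in MeOH), THF, 35 °C, monitored; NaHCO3 work-up
Reagents that add atoms: none
Why: Acid-catalysed acetal methanolysis removes all seven MOM groups, with formaldehyde trapped as dimethoxymethane; the mild temperature leaves the prenyl group, the chalcone and the C6 configuration untouched, and the 1,6-trans ketone cannot form the intramolecular ketal known for the 1,6-cis series.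

**Compound list**

1 | resorcinol | Oc1cccc(O)c1 | starting material
2 | 1,3-bis(methoxymethoxy)benzene | COCOc1cccc(OCOC)c1 | intermediate
3 | prenyl bromide (1-bromo-3-methylbut-2-ene) | CC(C)=CCBr | starting material
4 | [2,6-bis(methoxymethoxy)phenyl]lithium | [Li]c1c(OCOC)cccc1OCOC | intermediate
5 | 1,3-bis(methoxymethoxy)-2-(3-methylbut-2-en-1-yl)benzene | CC(C)=CCc1c(OCOC)cccc1OCOC | intermediate
6 | N-methoxy-N-methylacetamide | CC(=O)N(C)OC | starting material
7 | [2,4-bis(methoxymethoxy)-3-(3-methylbut-2-en-1-yl)phenyl]lithium | [Li]c1ccc(OCOC)c(CC=C(C)C)c1OCOC | intermediate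
8 | lithium 1-[2,4-bis(methoxymethoxy)-3-(3-methylbut-2-en-1-yl)phenyl]-1-[methoxy(methyl)amino]ethan-1-olate | CC(O[Li])(N(C)OC)c1ccc(OCOC)c(CC=C(C)C)c1OCOC | intermediate
9 | 1-[2,4-bis(methoxymethoxy)-3-(3-methylbut-2-en-1-yl)phenyl]ethan-1-one | CC(=O)c1ccc(OCOC)c(CC=C(C)C)c1OCOC | intermediate
10 | 1-[2-hydroxy-4-(methoxymethoxy)-3-(3-methylbut-2-en-1-yl)phenyl]ethan-1-one | CC(=O)c1ccc(OCOC)c(CC=C(C)C)c1O | intermediate
11 | 4-bromophenol | Oc1ccc(Br)cc1 | starting material
12 | 1-bromo-4-(methoxymethoxy)benzene | COCOc1ccc(Br)cc1 | intermediate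
13 | [4-(methoxymethoxy)phenyl]lithium | [Li]c1ccc(OCOC)cc1 | intermediate
14 | lithium (dimethylamino)[4-(methoxymethoxy)phenyl]methanolate | [Li]OC(N(C)C)c1ccc(OCOC)cc1 | intermediate
15 | 4-(methoxymethoxy)benzaldehyde | O=Cc1ccc(OCOC)cc1 | intermediate
16 | (E)-1-[2-hydroxy-4-(methoxymethoxy)-3-(3-methylbut-2-en-1-yl)phenyl]-3-[4-(methoxymethoxy)phenyl]prop-2-en-1-one (dienophile) | CC(C)=CCc1c(OCOC)ccc(C(=O)/C=C/c2ccc(OCOC)cc2)c1O | intermediate
17 | 1-[3-[(E)-3-hydroperoxy-3-methylbut-1-en-1-yl]-2,4-bis(methoxymethoxy)phenyl]ethan-1-one | CC(=O)c1ccc(OCOC)c(/C=C/C(C)(C)OO)c1OCOC | intermediate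
18 | 1-[3-[(E)-3-hydroxy-3-methylbut-1-en-1-yl]-2,4-bis(methoxymethoxy)phenyl]ethan-1-one | CC(=O)c1ccc(OCOC)c(/C=C/C(C)(C)O)c1OCOC | intermediate
19 | (2,4-dihydroxybenzylidene)dimethyliminium chloride | C[N+](C)=Cc1ccc(O)cc1O.[Cl-] | intermediate
20 | 2,4-dihydroxybenzaldehyde | O=Cc1ccc(O)cc1O | intermediate
21 | 2,4-bis(methoxymethoxy)benzaldehyde | O=Cc1ccc(OCOC)cc1OCOC | intermediate
22 | (E)-3-[2,4-bis(methoxymethoxy)phenyl]-1-[3-[(E)-3-hydroxy-3-methylbut-1-en-1-yl]-2,4-bis(methoxymethoxy)phenyl]prop-2-en-1-one | CC(C)(O)/C=C/c1c(OCOC)ccc(C(=O)/C=C/c2ccc(OCOC)cc2OCOC)c1OCOC | intermediate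
23 | (E)-3-[2,4-bis(methoxymethoxy)phenyl]-1-[2,4-bis(methoxymethoxy)-3-[(E)-3-methylbuta-1,3-dien-1-yl]phenyl]prop-2-en-1-one (diene) | C=C(C)/C=C/c1c(OCOC)ccc(C(=O)/C=C/c2ccc(OCOC)cc2OCOC)c1OCOC | intermediate
24 | (R)-VANOL borate ester of the phenol oxygen of 16 (carbonyl oxygen coordinated to boron; drawn without the dative bond) | CC(C)=CCc1c(OCOC)ccc(C(=O)/C=C/c2ccc(OCOC)cc2)c1OB1Oc2c(-c3c(O1)c4ccccc4cc3-c3ccccc3)c(-c3ccccc3)cc3ccccc23 | intermediate
25 | (R)-VANOL borate ester of the phenol oxygen of 26, (1S,5S,6R) | CC(C)=CCc1c(OCOC)ccc(C(=O)[C@H]2[C@@H](c3c(OCOC)ccc(C(=O)/C=C/c4ccc(OCOC)cc4OCOC)c3OCOC)C=C(C)C[C@@H]2c2ccc(OCOC)cc2)c1OB1Oc2c(-c3c(O1)c4ccccc4cc3-c3ccccc3)c(-c3ccccc3)cc3ccccc23 | intermediate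
26 | (1S,5S,6R) endo adduct, six MOM ethers, free 2-hydroxyl on the benzoyl ring (full name in step 13) | CC(C)=CCc1c(OCOC)ccc(C(=O)[C@H]2[C@@H](c3c(OCOC)ccc(C(=O)/C=C/c4ccc(OCOC)cc4OCOC)c3OCOC)C=C(C)C[C@@H]2c2ccc(OCOC)cc2)c1O | intermediate
27 | (1S,5S,6R) endo adduct, seven MOM ethers (full name in step 14) | CC(C)=CCc1c(OCOC)ccc(C(=O)[C@H]2[C@@H](c3c(OCOC)ccc(C(=O)/C=C/c4ccc(OCOC)cc4OCOC)c3OCOC)C=C(C)C[C@@H]2c2ccc(OCOC)cc2)c1OCOC | intermediate
28 | (1S,5S,6S) C6 epimer, seven MOM ethers (full name in step 15) | CC(C)=CCc1c(OCOC)ccc(C(=O)[C@@H]2[C@@H](c3c(OCOC)ccc(C(=O)/C=C/c4ccc(OCOC)cc4OCOC)c3OCOC)C=C(C)C[C@@H]2c2ccc(OCOC)cc2)c1OCOC | intermediate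
29 | (E)-1-[3-[(1S,5S,6S)-6-[2,4-dihydroxy-3-(3-methylbut-2-en-1-yl)benzoyl]-5-(4-hydroxyphenyl)-3-methylcyclohex-2-en-1-yl]-2,4-dihydroxyphenyl]-3-(2,4-dihydroxyphenyl)prop-2-en-1-one | CC(C)=CCc1c(O)ccc(C(=O)[C@@H]2[C@@H](c3c(O)ccc(C(=O)/C=C/c4ccc(O)cc4O)c3O)C=C(C)C[C@@H]2c2ccc(O)cc2)c1O | target

**Totals**

Total step count: 16.
Longest linear sequence: 10 steps (steps 1, 2, 3, 8, 11, 12, 13, 14, 15, 16), which is below two thirds of 16.

**Three steps most likely to fail**

Step 15 (C6 epimerisation). The equilibrium between 27 and 28 may lie on the side of 27, since both epimers have one cis relation. Fallback: replace thermodynamic control by reagent-controlled kinetic protonation. Setting out from 27, KN(SiMe3)2 and Me3SiCl in THF at −78 °C give the trimethylsilyl enol ether F5 (ring C1 and C5 unchanged, enol ether geometry not assigned). F5 is then protonated in toluene with a catalytic chiral BINOL-derived N-triflyl thiophosphoramide and phenol as the stoichiometric proton source. The catalyst antipode that delivers the proton to the face syn to the C1 aryl is chosen, which returns the route at 28.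

Step 13 (asymmetric Diels–Alder). The endo/exo ratio is expected near 1:1, and the facial control of the borate on these heavily MOM-substituted partners is untested. Fallback: racemic cycloaddition followed by resolution. Setting out from 16 and 23, Ag nanoparticles on SiO2 (zerovalent silver) in 1,2-dichloroethane at 50 °C give the racemic endo adduct, that is 26 together with its (1R,5R,6S) enantiomer F4. After chromatographic removal of the exo isomers, preparative chiral-phase HPLC separates the two, and the route is rejoined at 26.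

Step 8 (Schenck ene reaction). The ene reaction can also give the secondary hydroperoxide regioisomer, and the electron-rich arene can be over-oxidised. Fallback: build the same side chain by cross-coupling. Setting out from 1, Nencki acylation (AcOH, ZnCl2, 140 °C) gives 1-(2,4-dihydroxyphenyl)ethan-1-one F1. Iodination between the two hydroxyls (I2/HIO3, EtOH/H2O, rt) gives 1-(2,4-dihydroxy-3-iodophenyl)ethan-1-one F2. MOMCl/i-Pr2NEt gives 1-[3-iodo-2,4-bis(methoxymethoxy)phenyl]ethan-1-one F3. Heck coupling of F3 with 2-methylbut-3-en-2-ol (Pd(OAc)2, n-Bu4NCl, NaHCO3, DMF, 80 °C) gives the E-configured tertiary allylic alcohol and returns the route at 18.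

**Further compounds**

F1 | step 8 | 1-(2,4-dihydroxyphenyl)ethan-1-one | CC(=O)c1ccc(O)cc1O
F2 | step 8 | 1-(2,4-dihydroxy-3-iodophenyl)ethan-1-one | CC(=O)c1ccc(O)c(I)c1O
F3 | step 8 | 1-[3-iodo-2,4-bis(methoxymethoxy)phenyl]ethan-1-one | CC(=O)c1ccc(OCOC)c(I)c1OCOC
F4 | step 13 | (1R,5R,6S) enantiomer of 26 | CC(C)=CCc1c(OCOC)ccc(C(=O)[C@@H]2[C@H](c3c(OCOC)ccc(C(=O)/C=C/c4ccc(OCOC)cc4OCOC)c3OCOC)C=C(C)C[C@H]2c2ccc(OCOC)cc2)c1O
F5 | step 15 | trimethylsilyl enol ether of 27 (enol ether geometry not assigned) | CC(C)=CCc1c(OCOC)ccc(C(O[Si](C)(C)C)=C2[C@@H](c3c(OCOC)ccc(C(=O)/C=C/c4ccc(OCOC)cc4OCOC)c3OCOC)C=C(C)C[C@@H]2c2ccc(OCOC)cc2)c1OCOC
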